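The closed vessels hold equal charges of starting material and protic impurity, and they differ in free catalyst and temperature.

the same everywhere: starting material 0.30 M
- teal: protic impurity 0.30 M; free catalyst 0.11 mM; temperature 40 °C; run made earlier
- amber: protic impurity 0.30 M; free catalyst 0.21 mM; temperature 51 °C; run made earlier
- violet: protic impurity 0.30 M; free catalyst 0.58 mM; temperature 40 °C; run made earlier
- delta: protic impurity 0.300 M; free catalyst 0.50 mM; temperature 35 °C; time 2.0 min
- beta: protic impurity 0.300 M; free catalyst 0.30 mM; temperature 35 °C; time 2.0 min
- gamma: protic impurity 0.300 M; free catalyst 0.10 mM; temperature 55 °C; time 2.0 min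
- zeta: protic impurity 0.300 M; free catalyst 0.30 mM; temperature 55 °C; time 2.0 min
- alpha: protic impurity 0.300 M; free catalyst 0.10 mM; temperature 35 °C; time 2.0 min
- eta: protic impurity 0.300 M; free catalyst 0.50 mM; temperature 55 °C; time 2.0 min

| run | time / s | product / % |
|---|---|---|
| teal | 10.0 | 0.4 |
| teal | 20.0 | 5.7 |
| teal | 40.0 | 7.5 |
| teal | 60.0 | 10.0 |
| teal | 80.0 | 15.2 |
| amber | 10.0 | 6.6 |
| amber | 20.0 | 11.0 |
| amber | 25.0 | 13.4 |
| amber | 40.0 | 18.8 |
| violet | 10.0 | 12.3 |
| violet | 20.0 | 19.0 |
| violet | 40.0 | 36.0 |
| violet | 60.0 | 51.6 |
| violet | 80.0 | 60.9 |

(standard deviation of a reading: 1 percentage point)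

- ranking by amount of product, in percent of the starting material charged, from high to low, at 2.0 min (delta / beta / gamma / zeta / alpha / eta)
- the amount of product, in percent of the starting material charged of the flask you put first, at 2.0 min
- the amount of product, in percent of the starting material charged of the flask you put last, at 2.0 min



From violet's last reading I get 0.0202 /mM/s. I call this s, the specific rate: the pseudo-first-order constant for product, divided by c(free catalyst). Teal's last reading gives 0.0187 /mM/s, although its catalyst is lower by a factor of 5.27. So I reckon product from c(free catalyst) times time. Amber's last reading gives 0.0248 /mM/s, a factor of 1.23 for its step in temperature. I therefore treat temperature as a correction.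

Now I turn the question round. For zeta to pass delta, going from 35 °C to 55 °C must raise s by 1.67. Amber's factor, stretched over that step, gives 1.45, which falls short. So I rank by catalyst first and put hot above cold at equal catalyst. With s corrected to 0.0185 /mM/s at 35 °C and to 0.0267 /mM/s at eta's 55 °C, I reckon eta at 79.8%, delta at 67.0% and alpha at 19.9%.

The forecast differs from me: delta > eta > beta > zeta > alpha > gamma, with 60% (53% to 72%) first and 16% (11% to 21%) last. Its words are “The hot flasks stall, so the order is tentative.”

The flasks give delta > eta > zeta > beta > gamma > alpha, with 63.7% first and 15.3% last.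

    starting material + free catalyst ⇌ catalyst intermediate A (K = 10.0 /M, k = 2900 /M/s, Ea = 41.0 kJ/mol, ΔH = −57.0 kJ/mol)
    starting material + protic impurity → quenched substrate (k = 0.0120 /M/s, Ea = 64.0 kJ/mol)
    catalyst intermediate A ⇌ catalyst intermediate B (K = 0.380, k = 8.10 /s, Ea = 59.0 kJ/mol, ΔH = −25.0 kJ/mol)
    catalyst intermediate B → free catalyst + product (k = 59.0 /s, Ea = 73.0 kJ/mol)
    (constants at 35 °C)

Zeta stands above beta, as my s said, but eta ends 3.3 percentage points behind delta, with free catalyst at 98.9% and starting material at 1.33%. In alpha at 2.00 min, the quenching path uses starting material at 0.025 of the forward binding step alone, yet quenched substrate stands at 28.0% against product at 15.3%. Alpha read at 3.0 min is reckoned by s at 28.3%. The flask gives 21.9%, with quenched substrate at 35.3%.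

Readings and results are calculated with made-up constants, noise included.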